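**Retrosynthetic overview**

1. The last bond made is the benzylic ester C–O bond between the C6 CH2OH of ring A (alcohol 14) and the carboxyl group of ring B (haematommic acid 4). It is formed by Mitsunobu alkylation of the acid, so that the lactonization-prone hydroxy ester 14 never meets acid or base.
2. The strategy rests on ring A, which carries in unbroken sequence C1 CO2Me, C2 OH, C3 CH3, C4 OH, C5 H and C6 CH2O. This is the pattern of a methyl 3-methyl-2,4-dioxocyclohexane-1-carboxylate, so the ring is built saturated and fully substituted and is dehydrogenated afterwards.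
3. Ring A is disconnected across C1–C6 (Michael) and C2–C3 (Claisen) to dimethyl malonate 8 and enone 7; the enone comes from aldehyde 5 and phosphonate 6 by Horner–Wadsworth–Emmons olefination.
4. Ring B is bought aromatic as orsellinic acid 1 and taken through its allyl ester, C3 formylation and neutral deallylation, so that no hindered, decarboxylation-prone resorcylate has to be saponified.
5. Ring order: ring A is the only ring formed (step 5) and is aromatized in step 6; rings A and B are joined in step 8.

Key step: step 5

Remark on the chemistry: the target has no stereocentre, so dione 10 is made and used as a racemate; its SMILES shows one enantiomer of the trans pair, and 10 is written as one enol tautomer.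

**Route**

Step 1
Reactants: 1 orsellinic acid (2,4-dihydroxy-6-methylbenzoic acid)
Product: 2 allyl 2,4-dihydroxy-6-methylbenzoate
Conditions: allyl bromide (1.05 equiv), KHCO3 (1.1 equiv), DMF, rt
Reagents that add atoms: allyl bromide, C=CCBr
Why: SN2 O-alkylation of the carboxylate, in which bicarbonate ionizes only the carboxyl group, so both phenols stay free and room temperature avoids decarboxylation.

Step 2
Reactants: 2 allyl 2,4-dihydroxy-6-methylbenzoate
Product: 3 allyl 3-formyl-2,4-dihydroxy-6-methylbenzoate
Conditions: TiCl4 (3 equiv), Cl2CHOMe (1.2 equiv), CH2Cl2, –10 to 0 °C; then ice-cold 1 M HCl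
Reagents that add atoms: dichloromethyl methyl ether, COC(Cl)Cl; water, O
Why: Rieche formylation, in which titanium held by the C2 phenoxide–ester chelate (and the C4 oxygen) should deliver the electrophile to C3, the carbon ortho to both oxygens, while the allyl ester resists the Lewis acid and any C5 aldehyde is removed by crystallization.

Step 3
Reactants: 3 allyl 3-formyl-2,4-dihydroxy-6-methylbenzoate
Product: 4 3-formyl-2,4-dihydroxy-6-methylbenzoic acid (haematommic acid)
Conditions: Pd(PPh3)4 (3 mol%), p-TolSO2Na (1.2 equiv), THF/MeOH, rt; then cold 1 M HCl, no heating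
Reagents that add atoms: none
Why: Tsuji–Trost deallylation, in which zerovalent palladium ionizes the allyl ester to a pi-allyl complex that the sulfinate captures, releasing the acid at room temperature without touching the aldehyde and without the heat that would decarboxylate it.

Step 4
Reactants: 5 benzyloxyacetaldehyde; 6 dimethyl (2-oxobutyl)phosphonate
Product: 7 (E)-6-(benzyloxy)hex-4-en-3-one
Conditions: LiCl (1.2 equiv), iPr2NEt (1.1 equiv), MeCN, 0 °C to rt
Reagents that add atoms: none
Why: Horner–Wadsworth–Emmons olefination under Masamune–Roush conditions, where the stabilized keto phosphonate gives the E enone and the mild amine base spares the enolizable alpha-alkoxy aldehyde.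

Step 5
Reactants: 8 dimethyl malonate; 7 (E)-6-(benzyloxy)hex-4-en-3-one
Product: 10 racemic trans methyl 6-[(benzyloxy)methyl]-2-hydroxy-3-methyl-4-oxocyclohex-2-ene-1-carboxylate, via Michael adduct 9 (not isolated)
Conditions: NaOMe (1.1 equiv), MeOH, 0 °C to rt, then reflux; 1 M HCl to pH 3 at 0 °C
Reagents that add atoms: none
Why: Michael–Claisen annulation, the known route from malonates and alk-1-enyl ethyl ketones to 2-methylcyclohexane-1,3-dione-4-carboxylates: the malonate anion adds to C5 of enone 7 (new C1–C6 bond of ring A) to give keto diester 9, whose ethyl-side ketone enolate then attacks one malonate ester carbonyl and expels methoxide (new C2–C3 bond). The ring closes in a 6-(enolendo)-exo-trig Claisen (Dieckmann-type) mode. C6 is created in the conjugate addition without facial control and C1 is epimerizable, so the product is a racemate that should settle as the trans (diequatorial) isomer; both centres are deleted in step 6 and need no control. The step needs 1,4- rather than 1,2-addition, which the soft stabilized malonate anion secures, and closure through the CH2 of the ethyl group, which the substrate secures because the enolate on the other side of the ketone could only form a four-membered ring. Deprotonation of the acidic dione by the released methoxide makes the sequence irreversible, and the benzyl ether sits gamma to every carbanion centre, so it cannot be lost by beta-elimination.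

Step 6
Reactants: 10 racemic trans methyl 6-[(benzyloxy)methyl]-2-hydroxy-3-methyl-4-oxocyclohex-2-ene-1-carboxylate
Product: 13 methyl 6-[(benzyloxy)methyl]-2,4-dihydroxy-3-methylbenzoate, via C3 bromide 11 (not isolated), via C1 bromide 12 (not isolated)
Conditions: Br2 (1.0 equiv), DMF, 0 °C; then 80 °C
Reagents that add atoms: none
Why: Halogenation–dehydrohalogenation aromatization of a cyclohexane-1,3-dione: the enol is brominated at C3 in the cold so that no free bromine remains when the arene appears, HBr then relays the bromine to the beta-keto ester carbon C1 by reversible debromination–rebromination, and loss of HBr across C1–C6 followed by enolization gives the resorcylate and removes both stereocentres, while DMF buffers the acid so that the benzyl ether survives.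

Step 7
Reactants: 13 methyl 6-[(benzyloxy)methyl]-2,4-dihydroxy-3-methylbenzoate
Product: 14 methyl 2,4-dihydroxy-6-(hydroxymethyl)-3-methylbenzoate
Conditions: H2 (1 atm), 10% Pd/C, EtOAc, rt, stopped at full conversion; filtered, concentrated below 25 °C and used at once
Reagents that add atoms: none
Why: Catalytic hydrogenolysis of a benzyl ether, in which the unsubstituted benzyl C–O bond should be cleaved in preference to the ring A benzylic C–O bond (flanked by the ester on a pentasubstituted, poorly adsorbing arene), and the neutral aprotic medium slows both further reduction of the new benzylic alcohol and its closure onto the C1 ester.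

Step 8
Reactants: 14 methyl 2,4-dihydroxy-6-(hydroxymethyl)-3-methylbenzoate; 4 3-formyl-2,4-dihydroxy-6-methylbenzoic acid (1.1 equiv)
Product: 15 methyl 6-{[(3-formyl-2,4-dihydroxy-6-methylbenzoyl)oxy]methyl}-2,4-dihydroxy-3-methylbenzoate (target)
Conditions: PPh3 (1.2 equiv), DIAD (1.2 equiv, added slowly), THF, 0 °C to rt
Reagents that add atoms: none
Why: Mitsunobu esterification, in which the carboxylic acid is by far the most acidic partner and so protonates the betaine, and its carboxylate then displaces triphenylphosphine oxide from the primary benzylic oxyphosphonium ion under neutral conditions; the hindrance around the ring B carbonyl is irrelevant because the bond formed is O–CH2.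

**Compound list**

1 | orsellinic acid (2,4-dihydroxy-6-methylbenzoic acid) | Cc1cc(O)cc(O)c1C(=O)O | starting material
2 | allyl 2,4-dihydroxy-6-methylbenzoate | C=CCOC(=O)c1c(C)cc(O)cc1O | intermediate
3 | allyl 3-formyl-2,4-dihydroxy-6-methylbenzoate | C=CCOC(=O)c1c(C)cc(O)c(C=O)c1O | intermediate
4 | 3-formyl-2,4-dihydroxy-6-methylbenzoic acid (haematommic acid) | Cc1cc(O)c(C=O)c(O)c1C(=O)O | intermediate
5 | benzyloxyacetaldehyde | O=CCOCc1ccccc1 | starting material
6 | dimethyl (2-oxobutyl)phosphonate | CCC(=O)CP(=O)(OC)OC | starting material
7 | (E)-6-(benzyloxy)hex-4-en-3-one | CCC(=O)/C=C/COCc1ccccc1 | intermediate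
8 | dimethyl malonate | COC(=O)CC(=O)OC | starting material
9 | dimethyl 2-[1-(benzyloxy)-4-oxohexan-2-yl]propanedioate (racemic Michael adduct, not isolated) | CCC(=O)CC(COCc1ccccc1)C(C(=O)OC)C(=O)OC | intermediate
10 | (1RS,6SR)-methyl 6-[(benzyloxy)methyl]-2-hydroxy-3-methyl-4-oxocyclohex-2-ene-1-carboxylate (racemic trans; enol form of the 2,4-dione; the 1S,6R enantiomer is drawn) | COC(=O)[C@@H]1C(O)=C(C)C(=O)C[C@H]1COCc1ccccc1 | intermediate
11 | methyl 6-[(benzyloxy)methyl]-3-bromo-3-methyl-2,4-dioxocyclohexane-1-carboxylate (mixture of stereoisomers, not isolated) | COC(=O)C1C(=O)C(C)(Br)C(=O)CC1COCc1ccccc1 | intermediate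
12 | methyl 6-[(benzyloxy)methyl]-1-bromo-2-hydroxy-3-methyl-4-oxocyclohex-2-ene-1-carboxylate (mixture of stereoisomers, not isolated) | COC(=O)C1(Br)C(O)=C(C)C(=O)CC1COCc1ccccc1 | intermediate
13 | methyl 6-[(benzyloxy)methyl]-2,4-dihydroxy-3-methylbenzoate | COC(=O)c1c(COCc2ccccc2)cc(O)c(C)c1O | intermediate
14 | methyl 2,4-dihydroxy-6-(hydroxymethyl)-3-methylbenzoate | COC(=O)c1c(CO)cc(O)c(C)c1O | intermediate
15 | methyl 6-{[(3-formyl-2,4-dihydroxy-6-methylbenzoyl)oxy]methyl}-2,4-dihydroxy-3-methylbenzoate | COC(=O)c1c(COC(=O)c2c(C)cc(O)c(C=O)c2O)cc(O)c(C)c1O | target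

**Step count**

Total: 8 steps. Longest linear sequence: 5 steps (steps 4 to 8, from aldehyde 5); the ring B branch (steps 1 to 3) joins at step 8.

**Steps most likely to fail, with fallbacks**

Step 8 (Mitsunobu coupling). The benzylic oxyphosphonium ion formed from 14 may be captured by a phenol oxygen instead of the carboxylate (O-alkylation and oligomers). It may also be captured by the neighbouring C1 ester carbonyl with loss of the methyl group (phthalide closure). The fallback separates activation from esterification. It sets out from 14: Appel bromination (CBr4, PPh3, CH2Cl2, 0 °C) should give methyl 6-(bromomethyl)-2,4-dihydroxy-3-methylbenzoate F1. This bromide is added to the potassium salt of acid 4 (KHCO3, 1.0 equiv, DMF, rt), and SN2 displacement by the carboxylate comes back to the route at target 15. Bicarbonate ionizes only the carboxyl group, so the phenols stay protonated and unreactive.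

Step 7 (hydrogenolysis). Hydrogen may cleave the ring A benzylic C–O bond or reduce the freed benzylic alcohol further, both ending in a C6 methyl group; the freed alcohol may also close onto the C1 ester during isolation. The fallback carries the C6 oxygen as a silyl ether and releases it with buffered fluoride, so no reductive step touches the benzylic carbon. It sets out from phosphonate 6: olefination of purchased 2-[(tert-butyldiphenylsilyl)oxy]acetaldehyde (O=CCO[Si](c1ccccc1)(c1ccccc1)C(C)(C)C) under the step 4 conditions should give (E)-6-[(tert-butyldiphenylsilyl)oxy]hex-4-en-3-one F2. NaOMe in MeOH with malonate 8 should then give, through dimethyl 2-{1-[(tert-butyldiphenylsilyl)oxy]-4-oxohexan-2-yl}propanedioate F3 (not isolated), racemic trans methyl 6-{[(tert-butyldiphenylsilyl)oxy]methyl}-2-hydroxy-3-methyl-4-oxocyclohex-2-ene-1-carboxylate F4; the silyl ether is expected to survive because methoxide is consumed first by the malonate and then by the acidic dione. Br2 in DMF as in step 6 passes through methyl 3-bromo-6-{[(tert-butyldiphenylsilyl)oxy]methyl}-3-methyl-2,4-dioxocyclohexane-1-carboxylate F5 and methyl 1-bromo-6-{[(tert-butyldiphenylsilyl)oxy]methyl}-2-hydroxy-3-methyl-4-oxocyclohex-2-ene-1-carboxylate F6 (neither isolated) to methyl 6-{[(tert-butyldiphenylsilyl)oxy]methyl}-2,4-dihydroxy-3-methylbenzoate F7. TBAF buffered with AcOH (THF, 0 °C) then removes the silyl group and comes back to the route at 14, which is used at once in step 8.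

Step 6 (aromatization). Bromine may be transferred from the bromo dione to the newly formed, strongly activated arene (bromination at C5), which leaves part of 10 unoxidized; loss of HBr may also be incomplete. The fallback over-brominates on purpose and removes the nuclear halogen reductively, the classical way from dihydroresorcylates to resorcylates. It sets out from 10: Br2 (2.1 equiv, DMF, 0 °C then 80 °C) should give methyl 6-[(benzyloxy)methyl]-5-bromo-2,4-dihydroxy-3-methylbenzoate F8. H2, 10% Pd/C and NaOAc in EtOAc then cleave the C5–Br bond and the benzyl ether in one operation, and the route is rejoined at 14.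

**Further compounds**

F1 | step 8 | methyl 6-(bromomethyl)-2,4-dihydroxy-3-methylbenzoate | COC(=O)c1c(CBr)cc(O)c(C)c1O
F2 | step 7 | (E)-6-[(tert-butyldiphenylsilyl)oxy]hex-4-en-3-one | CCC(=O)/C=C/CO[Si](c1ccccc1)(c1ccccc1)C(C)(C)C
F3 | step 7 | dimethyl 2-{1-[(tert-butyldiphenylsilyl)oxy]-4-oxohexan-2-yl}propanedioate (racemic) | CCC(=O)CC(CO[Si](c1ccccc1)(c1ccccc1)C(C)(C)C)C(C(=O)OC)C(=O)OC
F4 | step 7 | (1RS,6SR)-methyl 6-{[(tert-butyldiphenylsilyl)oxy]methyl}-2-hydroxy-3-methyl-4-oxocyclohex-2-ene-1-carboxylate (racemic trans, one enantiomer drawn) | COC(=O)[C@@H]1C(O)=C(C)C(=O)C[C@H]1CO[Si](c1ccccc1)(c1ccccc1)C(C)(C)C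
F5 | step 7 | methyl 3-bromo-6-{[(tert-butyldiphenylsilyl)oxy]methyl}-3-methyl-2,4-dioxocyclohexane-1-carboxylate (mixture of stereoisomers) | COC(=O)C1C(=O)C(C)(Br)C(=O)CC1CO[Si](c1ccccc1)(c1ccccc1)C(C)(C)C
F6 | step 7 | methyl 1-bromo-6-{[(tert-butyldiphenylsilyl)oxy]methyl}-2-hydroxy-3-methyl-4-oxocyclohex-2-ene-1-carboxylate (mixture of stereoisomers) | COC(=O)C1(Br)C(O)=C(C)C(=O)CC1CO[Si](c1ccccc1)(c1ccccc1)C(C)(C)C
F7 | step 7 | methyl 6-{[(tert-butyldiphenylsilyl)oxy]methyl}-2,4-dihydroxy-3-methylbenzoate | COC(=O)c1c(CO[Si](c2ccccc2)(c2ccccc2)C(C)(C)C)cc(O)c(C)c1O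
F8 | step 6 | methyl 6-[(benzyloxy)methyl]-5-bromo-2,4-dihydroxy-3-methylbenzoate | COC(=O)c1c(COCc2ccccc2)c(Br)c(O)c(C)c1O
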